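**Plan** (target numbered as 7-oxabicyclo[4.1.0]hept-3-en-2-one: C1 chain-bearing epoxide carbon, C2 C=O, C3 H, C4 Me, C5 OAc, C6 epoxide CH)
1. Retrosynthesis cuts, in order: the O-acetyl and O-silyl groups; the C5–H bond (back to a C5 ketone masked as a ketal); the epoxide C1–O and C6–O bonds (back to a quinone monoketal and its phenol 18); the C1–C2 ring bond; the C5–C6 bond.
2. Enabling feature: C2 and C5 carry oxygen para to each other, with C3–H/C4–Me on one side and C6–H/C1–chain on the other. This is the pattern of a 4-alkoxy-4-alkenylcyclobut-2-enone (C2, C3, C4, C5 in the four-membered ring, C6=C1 as the alkenyl arm), which grows by two atoms into the six-membered carbocycle on heating.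
3. Forward: chain stannane 5 (from farnesyl acetate) and squarate-derived monoketal 11 are joined at C5–C6; cyclobutenone 15 is expanded to phenol 18 (C1–C2 bond), which emerges with free OH on C2 and OMe on C5, so the two oxygens stay differentiated.
4. Phenol 18 is dearomatised to the quinone monoketal, epoxidised at C1=C6, deketalised, reduced at C5, acetylated and desilylated.
5. Stereochemistry: the chain E-alkenes come from farnesyl acetate and an E-selective SeO2 oxidation; C1 and C6 from nucleophilic epoxidation controlled by a C2-symmetric (2R,4R)-pentane-2,4-diol ketal; C5 from hydride attack anti to the epoxide oxygen.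

Key step: step 8

Assumption: in step 11 the peroxide is taken to add to the axial β-CH of the favoured dioxane chair of 20, anti to the syn-axial methyl, which for the (2R,4R)-diol gives the target epoxide; if the sense proves opposite, (2S,4S)-pentane-2,4-diol is used in step 10 and nothing else changes.

TBDPS = tert-butyldiphenylsilyl. Compounds 1, 4 and 6 are commercial.

**Step 1**
Reactants: 1 (2E,6E)-farnesyl acetate
Product: 2 (2E,6E,10E)-12-hydroxy-3,7,11-trimethyldodeca-2,6,10-trien-1-yl acetate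
Conditions: SeO2 (cat.), t-BuOOH, salicylic acid (cat.), CH2Cl2, rt
Reagents that add atoms: tert-butyl hydroperoxide, CC(C)(C)OO (oxygen source; SeO2 is catalytic)
Why: SeO2-catalysed allylic oxidation (ene reaction, then [2,3]-sigmatropic shift) should attack the most electron-rich terminal trisubstituted alkene at its (E)-methyl group, the 2,3-alkene being deactivated by the allylic acetate, to give the (10E)-allylic alcohol.

**Step 2**
Reactants: 2 (2E,6E,10E)-12-hydroxy-3,7,11-trimethyldodeca-2,6,10-trien-1-yl acetate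
Product: 3 (2E,6E,10E)-12-(TBDPS-oxy)-3,7,11-trimethyldodeca-2,6,10-trien-1-yl acetate
Conditions: TBDPSCl, imidazole, CH2Cl2, rt
Reagents that add atoms: tert-butyl(chloro)diphenylsilane, CC(C)(C)[Si](Cl)(c1ccccc1)c1ccccc1
Why: standard silylation of a primary allylic alcohol; the TBDPS ether should survive the organolithium, oxidant, base and dilute-acid steps that follow.

**Step 3**
Reactants: 3 (2E,6E,10E)-12-(TBDPS-oxy)-3,7,11-trimethyldodeca-2,6,10-trien-1-yl acetate; 4 (E)-1,2-bis(tributylstannyl)ethene (3 equiv)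
Product: 5 tributyl[(1E,4E,8E,12E)-14-(TBDPS-oxy)-5,9,13-trimethyltetradeca-1,4,8,12-tetraen-1-yl]stannane
Conditions: Pd(dba)2 (cat.), LiCl, DMF, rt to 40 °C
Reagents that add atoms: none
Why: Stille coupling of an allylic acetate: Pd(0) ionises the acetate to a π-allyl complex that, after transmetalation, should couple at the primary terminus with retention of alkene geometry, while the excess bis-stannane keeps the reaction at mono-coupling and leaves an (E)-vinylstannane.

**Step 4**
Reactants: 6 dimethyl squarate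
Product: 9 monoketal 3,4,4-trimethoxy-2-methylcyclobut-2-en-1-one, via lithium alkoxide 7 (not isolated), via trifluoroacetate 8 (not isolated)
Conditions: MeLi, THF, −78 °C; TFAA, −78 °C; MeOH, −78 to 0 °C
Reagents that add atoms: methyllithium, [Li]C; methanol, CO
Why: 1,2-addition of MeLi to one squarate carbonyl, trifluoroacetylation and ionisation give an alkoxy-stabilised cyclobutenyl cation that methanol should trap at the α-alkoxy carbon (squarate-to-dione-monoacetal chemistry), placing the methyl next to the remaining carbonyl.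

**Step 5**
Reactants: 9 monoketal 3,4,4-trimethoxy-2-methylcyclobut-2-en-1-one
Product: 11 enone 4,4-dimethoxy-2-methylcyclobut-2-en-1-one, via cyclobutenol 10 (not isolated)
Conditions: DIBAL-H, THF, −78 °C; then 1 M HCl, 0 °C
Reagents that add atoms: water, O
Why: Stork–Danheiser transposition: 1,2-reduction of the vinylogous ester followed by acid-induced enol ether hydrolysis with loss of the allylic hydroxyl should give the transposed enone with H on the β-carbon, the α-keto ketal being deactivated towards brief cold acid.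

**Step 6**
Reactants: 5 tributyl[(1E,4E,8E,12E)-14-(TBDPS-oxy)-5,9,13-trimethyltetradeca-1,4,8,12-tetraen-1-yl]stannane; 11 enone 4,4-dimethoxy-2-methylcyclobut-2-en-1-one
Product: 14 methyl ether 1,4,4-trimethoxy-2-methyl-1-[(1E,4E,8E,12E)-14-(TBDPS-oxy)-5,9,13-trimethyltetradeca-1,4,8,12-tetraen-1-yl]cyclobut-2-ene (racemic), via alkenyllithium 12 (not isolated), via lithium alkoxide 13 (not isolated)
Conditions: n-BuLi (0.95 equiv), THF, −78 °C; 11, −78 °C; MeOTf, −78 to 0 °C
Reagents that add atoms: methyl trifluoromethanesulfonate, COS(=O)(=O)C(F)(F)F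
Why: Sn–Li exchange with retention gives the (E)-alkenyllithium, which should add 1,2 to the only carbonyl of 11 (so the carbinol carbon lies next to C–Me, the regiochemistry being fixed by the ketal) before in situ O-methylation; at −78 °C deprotonation of the doubly allylic CH2 is slow.

**Step 7**
Reactants: 14 methyl ether (ketal)
Product: 15 cyclobutenone 4-methoxy-3-methyl-4-[(1E,4E,8E,12E)-14-(TBDPS-oxy)-5,9,13-trimethyltetradeca-1,4,8,12-tetraen-1-yl]cyclobut-2-en-1-one (racemic)
Conditions: 0.5 M H2SO4 (aq.), THF, 0 °C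
Reagents that add atoms: water, O
Why: acetal hydrolysis through the dialkoxycarbenium ion should be much faster than ionisation of the tertiary methyl ether, which becomes deactivated α to the new carbonyl; TBDPS tolerates dilute acid.

**Step 8**
Reactants: 15 cyclobutenone (racemic)
Product: 18 phenol 2-[(2E,6E,10E)-12-(TBDPS-oxy)-3,7,11-trimethyldodeca-2,6,10-trien-1-yl]-4-methoxy-5-methylphenol, via dienylketene 16 (not isolated), via cyclohexa-2,4-dienone 17 (not isolated)
Conditions: PhMe (degassed, dilute), 110 °C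
Reagents that add atoms: none
Why: Heating opens the cyclobutenone by conrotatory 4π electrocyclic cleavage of the C(=O)–C(OMe) bond, and the methoxy donor rotates outward so that the alkenyl arm ends up cis to the ketene in dienylketene 16. Thermal disrotatory 6π electrocyclisation then joins the ketene carbon to the alkene terminus, closing the six-membered carbocycle as dienone 17, which enolises to the aromatic phenol 18. The closest known reaction type is the Moore rearrangement of 4-alkenyl-4-alkoxycyclobutenones to hydroquinone monoethers, related to the Danheiser benzannulation. No stereocentre is created: the racemic carbinol centre of 15 is destroyed on ring opening and the sp3 centre of 17 on tautomerisation, and the chain E-alkenes are not involved. The step needs regiochemical fidelity (free OH next to the chain, OMe next to the methyl), which follows because the ketene carbonyl becomes the phenol oxygen and the H/Me placement was fixed in 15 by the monoketal route. It also needs outward rotation of the methoxy group, which π-donor substituents on the sp3 ring carbon enforce.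

**Step 9**
Reactants: 18 phenol
Product: 19 quinone monoketal 4,4-dimethoxy-5-methyl-2-[(2E,6E,10E)-12-(TBDPS-oxy)-3,7,11-trimethyldodeca-2,6,10-trien-1-yl]cyclohexa-2,5-dien-1-one
Conditions: PhI(OAc)2, MeOH, 0 °C
Reagents that add atoms: methanol, CO
Why: oxidative dearomatisation of a p-methoxyphenol by the λ3-iodane with para attack of methanol should give the monoketal at the former OMe carbon; isolated trisubstituted alkenes are inert to the reagent.

**Step 10**
Reactants: 19 quinone monoketal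
Product: 20 chiral ketal (2R,4R)-2,4,11-trimethyl-8-[(2E,6E,10E)-12-(TBDPS-oxy)-3,7,11-trimethyldodeca-2,6,10-trien-1-yl]-1,5-dioxaspiro[5.5]undeca-7,10-dien-9-one
Conditions: (2R,4R)-pentane-2,4-diol, PPTS (cat.), PhH, 4 Å MS, 50 °C
Reagents that add atoms: (2R,4R)-pentane-2,4-diol, C[C@@H](O)C[C@@H](C)O
Why: acid-catalysed transacetalisation driven by removal of methanol; the C2-symmetric diol creates no stereocentre at the spiro carbon and makes the two faces of the dienone diastereotopic.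

**Step 11**
Reactants: 20 chiral ketal
Product: 21 epoxide (1R,6S,4'R,6'R)-4,4',6'-trimethyl-1-[(2E,6E,10E)-12-(TBDPS-oxy)-3,7,11-trimethyldodeca-2,6,10-trien-1-yl]spiro[7-oxabicyclo[4.1.0]hept-3-ene-5,2'-[1,3]dioxan]-2-one
Conditions: Ph3COOH pre-mixed with KHMDS (sub-stoichiometric), THF, −35 °C
Reagents that add atoms: trityl hydroperoxide, OOC(c1ccccc1)(c1ccccc1)c1ccccc1
Why: Weitz–Scheffer nucleophilic epoxidation: the peroxide anion should add to the unsubstituted β-carbon next to the ketal (not to the methyl-bearing β-carbon), and in the favoured dioxane chair this CH is axial and shielded on one face by the syn-axial methyl, so attack from the open face sets both epoxide centres; the diastereomers are separable.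

**Step 12**
Reactants: 21 epoxide
Product: 22 epoxy dione (1R,6S)-4-methyl-1-[(2E,6E,10E)-12-(TBDPS-oxy)-3,7,11-trimethyldodeca-2,6,10-trien-1-yl]-7-oxabicyclo[4.1.0]hept-3-ene-2,5-dione
Conditions: TsOH·H2O (cat.), THF–H2O, 45 °C
Reagents that add atoms: water, O
Why: acid hydrolysis of the ketal releases the auxiliary; the epoxide α to a ketone is deactivated towards acid opening, and the TBDPS ether and trisubstituted alkenes tolerate dilute sulfonic acid.

**Step 13**
Reactants: 22 epoxy dione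
Product: 23 epoxy alcohol (1R,5R,6R)-5-hydroxy-4-methyl-1-[(2E,6E,10E)-12-(TBDPS-oxy)-3,7,11-trimethyldodeca-2,6,10-trien-1-yl]-7-oxabicyclo[4.1.0]hept-3-en-2-one
Conditions: NaBH4, CeCl3·7H2O, MeOH, −78 °C
Reagents that add atoms: none
Why: Luche 1,2-reduction should take the C5 carbonyl (flanked by the epoxide CH), because the C2 carbonyl is shielded on both faces by the epoxide oxygen and the chain on quaternary C1 and is deactivated by the β-methyl; hydride enters anti to the epoxide oxygen, giving the cis-epoxy alcohol (5R).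

**Step 14**
Reactants: 23 epoxy alcohol
Product: 24 acetate (1R,5R,6R)-4-methyl-2-oxo-1-[(2E,6E,10E)-12-(TBDPS-oxy)-3,7,11-trimethyldodeca-2,6,10-trien-1-yl]-7-oxabicyclo[4.1.0]hept-3-en-5-yl acetate
Conditions: Ac2O, pyridine, DMAP (cat.), CH2Cl2, 0 °C
Reagents that add atoms: acetic anhydride, CC(=O)OC(C)=O
Why: DMAP-catalysed acylation of the secondary alcohol with retention; the cis arrangement of hydroxyl and epoxide oxygen rules out Payne rearrangement.

**Step 15**
Reactants: 24 acetate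
Product: 25 yanuthone L, (1R,5R,6R)-1-[(2E,6E,10E)-12-hydroxy-3,7,11-trimethyldodeca-2,6,10-trien-1-yl]-4-methyl-2-oxo-7-oxabicyclo[4.1.0]hept-3-en-5-yl acetate
Conditions: HF·pyridine, pyridine, THF, 0 °C to rt
Reagents that add atoms: none
Why: buffered fluoride cleavage of the Si–O bond should leave the secondary acetate, the epoxide and the enone untouched.

**Compound list**
1 | (2E,6E)-farnesyl acetate | CC(=O)OC/C=C(\C)CC/C=C(\C)CCC=C(C)C | starting material
2 | (2E,6E,10E)-12-hydroxy-3,7,11-trimethyldodeca-2,6,10-trien-1-yl acetate | CC(=O)OC/C=C(\C)CC/C=C(\C)CC/C=C(\C)CO | intermediate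
3 | (2E,6E,10E)-12-(TBDPS-oxy)-3,7,11-trimethyldodeca-2,6,10-trien-1-yl acetate | CC(=O)OC/C=C(\C)CC/C=C(\C)CC/C=C(\C)CO[Si](c1ccccc1)(c1ccccc1)C(C)(C)C | intermediate
4 | (E)-1,2-bis(tributylstannyl)ethene | CCCC[Sn](CCCC)(CCCC)/C=C/[Sn](CCCC)(CCCC)CCCC | starting material
5 | tributyl[(1E,4E,8E,12E)-14-(TBDPS-oxy)-5,9,13-trimethyltetradeca-1,4,8,12-tetraen-1-yl]stannane | CCCC[Sn](CCCC)(CCCC)/C=C/C/C=C(\C)CC/C=C(\C)CC/C=C(\C)CO[Si](c1ccccc1)(c1ccccc1)C(C)(C)C | intermediate
6 | dimethyl squarate (3,4-dimethoxycyclobut-3-ene-1,2-dione) | COC1=C(OC)C(=O)C1=O | starting material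
7 | lithium 2,3-dimethoxy-1-methyl-4-oxocyclobut-2-en-1-olate (racemic) | [Li+].[O-]C1(C)C(OC)=C(OC)C1=O | intermediate
8 | 2,3-dimethoxy-1-methyl-4-oxocyclobut-2-en-1-yl trifluoroacetate (racemic) | CC1(OC(=O)C(F)(F)F)C(OC)=C(OC)C1=O | intermediate
9 | 3,4,4-trimethoxy-2-methylcyclobut-2-en-1-one | COC1=C(C)C(=O)C1(OC)OC | intermediate
10 | 3,4,4-trimethoxy-2-methylcyclobut-2-en-1-ol (racemic; aluminium alkoxide before work-up) | COC1=C(C)C(O)C1(OC)OC | intermediate
11 | 4,4-dimethoxy-2-methylcyclobut-2-en-1-one | COC1(OC)C=C(C)C1=O | intermediate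
12 | [(1E,4E,8E,12E)-14-(TBDPS-oxy)-5,9,13-trimethyltetradeca-1,4,8,12-tetraen-1-yl]lithium | [Li]/C=C/C/C=C(\C)CC/C=C(\C)CC/C=C(\C)CO[Si](c1ccccc1)(c1ccccc1)C(C)(C)C | intermediate
13 | lithium 4,4-dimethoxy-2-methyl-1-[(1E,4E,8E,12E)-14-(TBDPS-oxy)-5,9,13-trimethyltetradeca-1,4,8,12-tetraen-1-yl]cyclobut-2-en-1-olate (racemic) | [Li+].[O-]C1(/C=C/C/C=C(\C)CC/C=C(\C)CC/C=C(\C)CO[Si](c2ccccc2)(c2ccccc2)C(C)(C)C)C(C)=CC1(OC)OC | intermediate
14 | 1,4,4-trimethoxy-2-methyl-1-[(1E,4E,8E,12E)-14-(TBDPS-oxy)-5,9,13-trimethyltetradeca-1,4,8,12-tetraen-1-yl]cyclobut-2-ene (racemic) | COC1(/C=C/C/C=C(\C)CC/C=C(\C)CC/C=C(\C)CO[Si](c2ccccc2)(c2ccccc2)C(C)(C)C)C(C)=CC1(OC)OC | intermediate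
15 | 4-methoxy-3-methyl-4-[(1E,4E,8E,12E)-14-(TBDPS-oxy)-5,9,13-trimethyltetradeca-1,4,8,12-tetraen-1-yl]cyclobut-2-en-1-one (racemic) | COC1(/C=C/C/C=C(\C)CC/C=C(\C)CC/C=C(\C)CO[Si](c2ccccc2)(c2ccccc2)C(C)(C)C)C(C)=CC1=O | intermediate
16 | (5E,8E,12E,16E)-18-(TBDPS-oxy)-4-methoxy-3,9,13,17-tetramethyloctadeca-1,3,5,8,12,16-hexaen-1-one, C2 and C5 cis across C3=C4 | O=C=C/C(C)=C(OC)\C=C\C/C=C(\C)CC/C=C(\C)CC/C=C(\C)CO[Si](c1ccccc1)(c1ccccc1)C(C)(C)C | intermediate
17 | 4-methoxy-3-methyl-6-[(2E,6E,10E)-12-(TBDPS-oxy)-3,7,11-trimethyldodeca-2,6,10-trien-1-yl]cyclohexa-2,4-dien-1-one (racemic) | COC1=CC(C/C=C(\C)CC/C=C(\C)CC/C=C(\C)CO[Si](c2ccccc2)(c2ccccc2)C(C)(C)C)C(=O)C=C1C | intermediate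
18 | 2-[(2E,6E,10E)-12-(TBDPS-oxy)-3,7,11-trimethyldodeca-2,6,10-trien-1-yl]-4-methoxy-5-methylphenol | COc1cc(C/C=C(\C)CC/C=C(\C)CC/C=C(\C)CO[Si](c2ccccc2)(c2ccccc2)C(C)(C)C)c(O)cc1C | intermediate
19 | 4,4-dimethoxy-5-methyl-2-[(2E,6E,10E)-12-(TBDPS-oxy)-3,7,11-trimethyldodeca-2,6,10-trien-1-yl]cyclohexa-2,5-dien-1-one | COC1(OC)C=C(C/C=C(\C)CC/C=C(\C)CC/C=C(\C)CO[Si](c2ccccc2)(c2ccccc2)C(C)(C)C)C(=O)C=C1C | intermediate
20 | (2R,4R)-2,4,11-trimethyl-8-[(2E,6E,10E)-12-(TBDPS-oxy)-3,7,11-trimethyldodeca-2,6,10-trien-1-yl]-1,5-dioxaspiro[5.5]undeca-7,10-dien-9-one | C[C@@H]1C[C@@H](C)OC2(O1)C=C(C/C=C(\C)CC/C=C(\C)CC/C=C(\C)CO[Si](c1ccccc1)(c1ccccc1)C(C)(C)C)C(=O)C=C2C | intermediate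
21 | (1R,6S,4'R,6'R)-4,4',6'-trimethyl-1-[(2E,6E,10E)-12-(TBDPS-oxy)-3,7,11-trimethyldodeca-2,6,10-trien-1-yl]spiro[7-oxabicyclo[4.1.0]hept-3-ene-5,2'-[1,3]dioxan]-2-one | C[C@@H]1C[C@@H](C)OC2(O1)C(C)=CC(=O)[C@]3(C/C=C(\C)CC/C=C(\C)CC/C=C(\C)CO[Si](c1ccccc1)(c1ccccc1)C(C)(C)C)O[C@H]23 | intermediate
22 | (1R,6S)-4-methyl-1-[(2E,6E,10E)-12-(TBDPS-oxy)-3,7,11-trimethyldodeca-2,6,10-trien-1-yl]-7-oxabicyclo[4.1.0]hept-3-ene-2,5-dione | O=C1C(C)=CC(=O)[C@]2(C/C=C(\C)CC/C=C(\C)CC/C=C(\C)CO[Si](c3ccccc3)(c3ccccc3)C(C)(C)C)O[C@H]12 | intermediate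
23 | (1R,5R,6R)-5-hydroxy-4-methyl-1-[(2E,6E,10E)-12-(TBDPS-oxy)-3,7,11-trimethyldodeca-2,6,10-trien-1-yl]-7-oxabicyclo[4.1.0]hept-3-en-2-one | O[C@@H]1C(C)=CC(=O)[C@]2(C/C=C(\C)CC/C=C(\C)CC/C=C(\C)CO[Si](c3ccccc3)(c3ccccc3)C(C)(C)C)O[C@H]12 | intermediate
24 | (1R,5R,6R)-4-methyl-2-oxo-1-[(2E,6E,10E)-12-(TBDPS-oxy)-3,7,11-trimethyldodeca-2,6,10-trien-1-yl]-7-oxabicyclo[4.1.0]hept-3-en-5-yl acetate | CC(=O)O[C@@H]1C(C)=CC(=O)[C@]2(C/C=C(\C)CC/C=C(\C)CC/C=C(\C)CO[Si](c3ccccc3)(c3ccccc3)C(C)(C)C)O[C@H]12 | intermediate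
25 | yanuthone L, (1R,5R,6R)-1-[(2E,6E,10E)-12-hydroxy-3,7,11-trimethyldodeca-2,6,10-trien-1-yl]-4-methyl-2-oxo-7-oxabicyclo[4.1.0]hept-3-en-5-yl acetate | CC(=O)O[C@@H]1C(C)=CC(=O)[C@]2(C/C=C(\C)CC/C=C(\C)CC/C=C(\C)CO)O[C@H]12 | target

**Count**
Total steps: 15. Longest linear sequence: 13 steps (1 → 25 through steps 1, 2, 3, 6–15); the cyclobutenone branch 6 → 11 is 2 steps.

**Steps most likely to fail**

Step 11. The remote auxiliary may discriminate the two faces of the dienone poorly, or induce the opposite sense, and the robust dioxane may later resist hydrolysis. The fallback changes from auxiliary control to catalyst control and sets out from 19. Catalytic enantioselective phase-transfer epoxidation (t-BuOOH, aqueous NaOH, toluene, N-benzylcinchoninium- or N-benzylcinchonidinium-type quaternary ammonium salt, pseudo-enantiomer as required for the (1R,6S) product) should give the dimethyl ketal epoxide (1R,6S)-5,5-dimethoxy-4-methyl-1-[(2E,6E,10E)-12-(TBDPS-oxy)-3,7,11-trimethyldodeca-2,6,10-trien-1-yl]-7-oxabicyclo[4.1.0]hept-3-en-2-one F1. Its dimethyl ketal is hydrolysed under much milder conditions (montmorillonite K10, CH2Cl2, rt), and the route is rejoined at 22.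

Step 13. Hydride may be delivered syn to the epoxide oxygen through coordination to it, so that the trans-epoxy alcohol predominates; over-reduction is a lesser concern. The fallback sets out from 22 and uses the unwanted epimer productively. The reduction is run deliberately for that epimer (DIBAL-H, THF, −78 °C) to give (1R,5S,6R)-5-hydroxy-4-methyl-1-[(2E,6E,10E)-12-(TBDPS-oxy)-3,7,11-trimethyldodeca-2,6,10-trien-1-yl]-7-oxabicyclo[4.1.0]hept-3-en-2-one F2. Mitsunobu esterification with acetic acid (PPh3, DIAD, toluene, 0 °C) then inverts C5 and installs the acetate in one operation, returning to the route at 24.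

Step 3. The π-allylpalladium intermediate may isomerise by σ–π–σ interconversion (eroding the 4E geometry), undergo β-hydride elimination to trienes, or couple a second time with the product stannane. The fallback avoids π-allyl intermediates and sets out from 3. Methanolysis (K2CO3, MeOH) gives (2E,6E,10E)-12-(TBDPS-oxy)-3,7,11-trimethyldodeca-2,6,10-trien-1-ol F3. Appel bromination (CBr4, PPh3, CH2Cl2, 0 °C) gives the allylic bromide [(2E,6E,10E)-12-bromo-2,6,10-trimethyldodeca-2,6,10-trien-1-yl]oxy(tert-butyl)diphenylsilane F4. Copper-catalysed SN2 coupling with ethynylmagnesium bromide (CuBr·SMe2 cat., THF, 0 °C) gives the skipped enyne tert-butyl(diphenyl){[(2E,6E,10E)-2,6,10-trimethyltetradeca-2,6,10-trien-13-yn-1-yl]oxy}silane F5. Hydrozirconation with Schwartz reagent followed by iodine gives the (E)-vinyl iodide tert-butyl{[(2E,6E,10E,13E)-14-iodo-2,6,10-trimethyltetradeca-2,6,10,13-tetraen-1-yl]oxy}diphenylsilane F6. Iodine–lithium exchange (t-BuLi, 2 equiv, Et2O, −78 °C) then delivers the same alkenyllithium, so the route is rejoined at 12 and continues to 14 under the step 6 conditions.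

**Further compounds**
F1 | step 11 | (1R,6S)-5,5-dimethoxy-4-methyl-1-[(2E,6E,10E)-12-(TBDPS-oxy)-3,7,11-trimethyldodeca-2,6,10-trien-1-yl]-7-oxabicyclo[4.1.0]hept-3-en-2-one | COC1(OC)C(C)=CC(=O)[C@]2(C/C=C(\C)CC/C=C(\C)CC/C=C(\C)CO[Si](c3ccccc3)(c3ccccc3)C(C)(C)C)O[C@H]12
F2 | step 13 | (1R,5S,6R)-5-hydroxy-4-methyl-1-[(2E,6E,10E)-12-(TBDPS-oxy)-3,7,11-trimethyldodeca-2,6,10-trien-1-yl]-7-oxabicyclo[4.1.0]hept-3-en-2-one | O[C@H]1C(C)=CC(=O)[C@]2(C/C=C(\C)CC/C=C(\C)CC/C=C(\C)CO[Si](c3ccccc3)(c3ccccc3)C(C)(C)C)O[C@H]12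
F3 | step 3 | (2E,6E,10E)-12-(TBDPS-oxy)-3,7,11-trimethyldodeca-2,6,10-trien-1-ol | OC/C=C(\C)CC/C=C(\C)CC/C=C(\C)CO[Si](c1ccccc1)(c1ccccc1)C(C)(C)C
F4 | step 3 | [(2E,6E,10E)-12-bromo-2,6,10-trimethyldodeca-2,6,10-trien-1-yl]oxy(tert-butyl)diphenylsilane | BrC/C=C(\C)CC/C=C(\C)CC/C=C(\C)CO[Si](c1ccccc1)(c1ccccc1)C(C)(C)C
F5 | step 3 | tert-butyl(diphenyl){[(2E,6E,10E)-2,6,10-trimethyltetradeca-2,6,10-trien-13-yn-1-yl]oxy}silane | C#CC/C=C(\C)CC/C=C(\C)CC/C=C(\C)CO[Si](c1ccccc1)(c1ccccc1)C(C)(C)C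
F6 | step 3 | tert-butyl{[(2E,6E,10E,13E)-14-iodo-2,6,10-trimethyltetradeca-2,6,10,13-tetraen-1-yl]oxy}diphenylsilane | I/C=C/C/C=C(\C)CC/C=C(\C)CC/C=C(\C)CO[Si](c1ccccc1)(c1ccccc1)C(C)(C)C
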